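An hour at constant temperature is the run, and your hunch is to take the mean of second intermediate over that hour; test that before you lean on it.

| setting | alder | birch | elm |
|---|---|---|---|
| substrate | 0.10 M | 0.10 M | 0.10 M |
| partner | 0.210 M | 0.0700 M | 0.630 M |
| time | 1.0 h | 1.0 h | 1.0 h |

    substrate ⇌ open intermediate (K1 = 1.1, k1 = 0.17 min⁻¹)
    partner → second intermediate (k2 = 0.018 min⁻¹)
    open intermediate + second intermediate → target (k3 = 3.8 L mol⁻¹ min⁻¹)
    2 open intermediate → homo product (k4 = 1.5 L mol⁻¹ min⁻¹)
    target ⇌ isomer of the product (K5 = 25, k5 = 0.010 min⁻¹)
    crystals ⇌ target, rate k6*(cs6 - [target]) while solid is left; crystals form when [target] > cs6 (cs6 = 34 mM, k6 = 0.22 min⁻¹)

- percentages count the substrate that a species holds: one homo product counts as two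
- target is meant together with its crystals
- where a step has two of a species, its rate is k times that concentration squared, and two are used at each turn
- solid, in amounts per volume of the solution: crystals
- run time (alder): 1.0 h

* which of these there is most of at the end, counted by the substrate in it, alder (isomer of the product / homo product / target / substrate)
* which of these there is most of at the end, counted by the substrate in it, birch (isomer of the product / homo product / target / substrate)
* which of these there is most of at the end, counted by the substrate in it, elm (isomer of the product / homo product / target / substrate)
* final amount of the leader among these, as a percentage of the substrate charged, in alder
* final amount of the leader among these, as a percentage of the substrate charged, in birch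
* final amount of the leader among these, as a percentage of the substrate charged, in elm

Treat substrate and open intermediate as one pool, of which a share 0.524 is open at equilibrium. Let homo coupling alone halve that pool: this takes T = 12.1 min, one over twice the homo constant times the open share squared times the charge, and that is far shorter than the run. So use T as the clock. By T, partner has turned 19.6% of its charge into second intermediate, but the mean over the hour is 38.9%, twice that, so your mean overstates what the pool meets. Replace the curve by its value at T, and ignore what coupling consumes.

This gives D* = 0.211 M, the contest charge: the partner charge at which a pool still at full charge, with second intermediate held at its value at T, loses as much to homo product as to coupling, a pseudo-first-order step once second intermediate is held. Write x for D* over the flask's partner charge. Integrating the pool down to nothing then gives a coupled share of ln(1+x)/x, and in this reckoning the rest goes to homo product.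

Now, for alder and elm, hold dissolved target at its solubility for the whole hour, which by this reckoning leaks 20.4% of the substrate into isomer of the product.

In alder, x is 1.00 and the coupled share 69.3%, so target stands at 48.9%, more than homo product at 30.7%. In elm, x is 0.334 and the coupled share 86.3%, so target stands at 65.9%, more than homo product. In birch, x is 3.01 and the coupled share 46.2%, so homo product leads at 53.8%, more than target and isomer together.

The forecast says target at 46% in alder, homo product at 55.5% in birch and target at 63% in elm, holding for birch that “partner supply is too slow, so dimerisation wins”.

The flasks give target at 44.7% in alder, homo product at 58.7% in birch and target at 62.6% in elm. Alder ends with 37.4% of homo product against my 30.7%, and its target and isomer together hold 61.3% against my 69.3%. Take D* to the neighbour of alder charged with 0.084 M of partner: x is 2.51, the coupled share 50.1%, and homo product 49.9%. That neighbour ends with homo product ahead, at 55.6%.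

(The numbers come from no measurement; the rest is arithmetic.)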